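**Retrosynthetic overview**
1. The last step is one neutral hydrogenation. It turns Ar–C≡C–CMe2OH into the 3-hydroxy-3-methylbutyl chain and frees the three benzyl-masked phenols.
2. Key step (bold, metal-free): the C3–C1' bond and ring C are made together. The nucleophilic alpha-carbon of a ring A o-hydroxyaryl enaminone attacks a dearomatised ring B (a p-quinone monoacetal). Rearomatisation delivers 2'-OH and 5'-OMe already differentiated. The usual 3-iodochromone/boronate coupling and the deoxybenzoin route are set aside and used only as a fallback.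
3. Quinone monoacetal ⇐ 4-methoxyphenol (PhI(OAc)2/MeOH) ⇐ Baeyer–Villiger oxidation of a benzaldehyde ⇐ Sonogashira coupling of O-benzyl-2-bromoisovanillin with 2-methylbut-3-yn-2-ol.
4. Enaminone ⇐ phloroacetophenone (selective dibenzylation, then DMF-DMA).
5. Ring order: rings A and B are bought as arenes. Ring B is dearomatised and then rearomatised in the key step. Ring C is the only ring built, in the penultimate step.

**Assumption:** the target SMILES holds no stereocentre and no stereogenic double bond, so the compound is achiral and no stereocontrol is needed. The only stereo-element on the way, the E alkene of 3, is consumed in step 7.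

**Step 1**
Reactants: 1 2,4,6-trihydroxyacetophenone
Product: 2 1-[2,4-bis(benzyloxy)-6-hydroxyphenyl]ethan-1-one
Conditions: BnBr (2.1 equiv), K2CO3 (2.2 equiv), DMF, rt
Reagents that add atoms: benzyl bromide, BrCc1ccccc1
Why: Williamson ether synthesis in which the phenol chelated to the acetyl C=O is the poorest nucleophile, so two equivalents of BnBr stop at the 4,6-dibenzyl ether and leave the OH needed for ring C.

**Step 2**
Reactants: 2 1-[2,4-bis(benzyloxy)-6-hydroxyphenyl]ethan-1-one
Product: 3 (E)-1-[2,4-bis(benzyloxy)-6-hydroxyphenyl]-3-(dimethylamino)prop-2-en-1-one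
Conditions: DMF-DMA (3 equiv), toluene, 95 °C, 3 h
Reagents that add atoms: N,N-dimethylformamide dimethyl acetal, COC(OC)N(C)C
Why: Aminomethylenation (enaminone condensation) of the acidic acetyl CH3 gives the thermodynamically favoured E push–pull alkene, while the chelated phenol and the benzyl ethers are untouched.

**Step 3**
Reactants: 4 2-bromo-3-hydroxy-4-methoxybenzaldehyde (2-bromoisovanillin)
Product: 5 3-(benzyloxy)-2-bromo-4-methoxybenzaldehyde
Conditions: BnBr (1.1 equiv), K2CO3 (1.5 equiv), DMF, rt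
Reagents that add atoms: benzyl bromide, BrCc1ccccc1
Why: Williamson ether synthesis on the only phenol present masks the future 4'-OH with a group that the last step removes without acid.

**Step 4**
Reactants: 5 3-(benzyloxy)-2-bromo-4-methoxybenzaldehyde; 6 2-methylbut-3-yn-2-ol (1.5 equiv)
Product: 7 3-(benzyloxy)-2-(3-hydroxy-3-methylbut-1-yn-1-yl)-4-methoxybenzaldehyde
Conditions: PdCl2(PPh3)2 (5 mol %), CuI (5 mol %), Et3N/DMF, 80 °C, Ar
Reagents that add atoms: none
Why: Sonogashira coupling in which the ortho-formyl group speeds oxidative addition of zerovalent palladium into the flanked C–Br bond and the slim alkyne tolerates both ortho substituents, so all five side-chain carbons and the tertiary alcohol arrive in one step.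

**Step 5**
Reactants: 7 3-(benzyloxy)-2-(3-hydroxy-3-methylbut-1-yn-1-yl)-4-methoxybenzaldehyde
Product: 9 3-(benzyloxy)-2-(3-hydroxy-3-methylbut-1-yn-1-yl)-4-methoxyphenol, via aryl formate 8 (not isolated)
Conditions: mCPBA (1.3 equiv), CH2Cl2, 0 °C to rt; wash; then K2CO3 (0.1 equiv), MeOH, 0 °C, 15 min
Reagents that add atoms: mCPBA, O=C(OO)c1cccc(Cl)c1
Why: Baeyer–Villiger (Dakin-type) oxidation in which the para-methoxy group makes the aryl group migrate to give formate 8, the alkyne reacts far more slowly with peracid than the aldehyde does, and the formate is methanolysed cold and fast enough that the o-alkynylphenol does not close to a benzofuran.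

**Step 6**
Reactants: 9 3-(benzyloxy)-2-(3-hydroxy-3-methylbut-1-yn-1-yl)-4-methoxyphenol
Product: 10 3-(benzyloxy)-2-(3-hydroxy-3-methylbut-1-yn-1-yl)-4,4-dimethoxycyclohexa-2,5-dien-1-one
Conditions: PhI(OAc)2 (1.05 equiv), MeOH, 0 °C, 20 min; NaHCO3 work-up
Reagents that add atoms: methanol, CO
Why: Oxidative phenol dearomatisation by trivalent iodine places methanol on the methoxy-stabilised para carbon to give the p-quinone monoacetal, and the rigid alkyne keeps the tertiary OH from reaching the ring.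

**Step 7 (key step)**
Reactants: 3 (E)-1-[2,4-bis(benzyloxy)-6-hydroxyphenyl]-3-(dimethylamino)prop-2-en-1-one; 10 3-(benzyloxy)-2-(3-hydroxy-3-methylbut-1-yn-1-yl)-4,4-dimethoxycyclohexa-2,5-dien-1-one (1.3 equiv)
Product: 12 5,7-bis(benzyloxy)-3-[4-(benzyloxy)-2-hydroxy-3-(3-hydroxy-3-methylbut-1-yn-1-yl)-5-methoxyphenyl]-4H-chromen-4-one, via alpha-aryl enaminone 11 (not isolated)
Conditions: C6F5CO2H (1.2 equiv), (CF3)2CHOH/CH2Cl2 (1:1), 4 Å MS, 0 °C, slow addition of 3 to 10, then rt
Reagents that add atoms: none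
Why: Proposed new method: the acid/fluoroalcohol pair ionises one ketal C–O bond of 10 to a 4-methoxyphenoxenium-type cation whose only open electrophilic site is C6 (alpha to C=O, since C2 is blocked by the alkynyl group), the enaminone alpha-carbon of 3 (by far the best pi-nucleophile present, well above its own acyl-deactivated ring A) attacks there in SN2' fashion, loss of MeOH and tautomerisation rearomatise ring B to 11, and 11 closes as alpha-substituted o-hydroxyaryl enaminones do, by 6-endo-trig addition of the ring A OH and loss of Me2NH (closure by the new 2'-OH would be 5-endo-trig), with the stoichiometric acid holding Me2NH as its salt; the closest known reaction types are the Brønsted acid/fluoroalcohol-promoted coupling of p-quinone monoacetals with arene and alkene nucleophiles (same site of attack, same 2-substituted 4-methoxyphenol outcome) and the domino electrophile capture/chromone annulation of o-hydroxyaryl enaminones (halogenation, sulfenylation, radical arylation).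

**Step 8**
Reactants: 12 5,7-bis(benzyloxy)-3-[4-(benzyloxy)-2-hydroxy-3-(3-hydroxy-3-methylbut-1-yn-1-yl)-5-methoxyphenyl]-4H-chromen-4-one
Product: 13 5,7-dihydroxy-3-[2,4-dihydroxy-3-(3-hydroxy-3-methylbutyl)-5-methoxyphenyl]-4H-chromen-4-one (target)
Conditions: H2 (1 atm), 10% Pd/C, EtOAc/MeOH (1:1), rt, stopped at 5 equiv H2
Reagents that add atoms: none
Why: Heterogeneous catalytic hydrogenation/hydrogenolysis saturates the alkyne (2 H2) and cleaves the three aryl benzyl ethers (3 H2) under neutral conditions, so the tertiary alcohol cannot cyclise onto a flanking phenol to a 2,2-dimethylchroman, while the trisubstituted vinylogous-ester C2=C3 bond of the chromone is reduced much more slowly; no stereocentre is created.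

**Compound list**
1 | 2,4,6-trihydroxyacetophenone | CC(=O)c1c(O)cc(O)cc1O | starting material
2 | 1-[2,4-bis(benzyloxy)-6-hydroxyphenyl]ethan-1-one | CC(=O)c1c(O)cc(OCc2ccccc2)cc1OCc1ccccc1 | intermediate
3 | (E)-1-[2,4-bis(benzyloxy)-6-hydroxyphenyl]-3-(dimethylamino)prop-2-en-1-one | CN(C)/C=C/C(=O)c1c(O)cc(OCc2ccccc2)cc1OCc1ccccc1 | intermediate
4 | 2-bromo-3-hydroxy-4-methoxybenzaldehyde | O=Cc1ccc(OC)c(O)c1Br | starting material
5 | 3-(benzyloxy)-2-bromo-4-methoxybenzaldehyde | O=Cc1ccc(OC)c(OCc2ccccc2)c1Br | intermediate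
6 | 2-methylbut-3-yn-2-ol | C#CC(C)(C)O | starting material
7 | 3-(benzyloxy)-2-(3-hydroxy-3-methylbut-1-yn-1-yl)-4-methoxybenzaldehyde | O=Cc1ccc(OC)c(OCc2ccccc2)c1C#CC(C)(C)O | intermediate
8 | 3-(benzyloxy)-2-(3-hydroxy-3-methylbut-1-yn-1-yl)-4-methoxyphenyl formate (not isolated) | O=COc1ccc(OC)c(OCc2ccccc2)c1C#CC(C)(C)O | intermediate
9 | 3-(benzyloxy)-2-(3-hydroxy-3-methylbut-1-yn-1-yl)-4-methoxyphenol | Oc1ccc(OC)c(OCc2ccccc2)c1C#CC(C)(C)O | intermediate
10 | 3-(benzyloxy)-2-(3-hydroxy-3-methylbut-1-yn-1-yl)-4,4-dimethoxycyclohexa-2,5-dien-1-one | O=C1C=CC(OC)(OC)C(OCc2ccccc2)=C1C#CC(C)(C)O | intermediate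
11 | 2-[4-(benzyloxy)-2-hydroxy-3-(3-hydroxy-3-methylbut-1-yn-1-yl)-5-methoxyphenyl]-1-[2,4-bis(benzyloxy)-6-hydroxyphenyl]-3-(dimethylamino)prop-2-en-1-one (not isolated; push–pull alkene, E/Z not fixed) | CN(C)C=C(C(=O)c1c(O)cc(OCc2ccccc2)cc1OCc1ccccc1)c1cc(OC)c(OCc2ccccc2)c(C#CC(C)(C)O)c1O | intermediate
12 | 5,7-bis(benzyloxy)-3-[4-(benzyloxy)-2-hydroxy-3-(3-hydroxy-3-methylbut-1-yn-1-yl)-5-methoxyphenyl]-4H-chromen-4-one | O=c1c(-c2cc(OC)c(OCc3ccccc3)c(C#CC(C)(C)O)c2O)coc2cc(OCc3ccccc3)cc(OCc3ccccc3)c12 | intermediate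
13 | 5,7-dihydroxy-3-[2,4-dihydroxy-3-(3-hydroxy-3-methylbutyl)-5-methoxyphenyl]-4H-chromen-4-one (achiral) | COc1cc(-c2coc3cc(O)cc(O)c3c2=O)c(O)c(CCC(C)(C)O)c1O | target

**Total step count:** 8.
**Longest linear sequence:** 6 steps (4 → 5 → 7 → 9 → 10 → 12 → 13; steps 3 to 8).

**Three steps most likely to fail**

**Step 7** is the largest risk, with three failure modes.
- A proton may outrun the quinone monoacetal and give plain 5,7-bis(benzyloxy)chromone.
- C-protonation of 11 would open a 5-exo closure by the new 2'-OH, leading to a 3-aroylbenzofuran.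
- Michael attack next to the ketal carbon would put the chromone ortho to the OMe group.

The fallback gives up the dearomatisation logic for the classical cross-coupling. It sets out from 9 and 3 and comes back to the route at 13.
- BnBr/K2CO3 converts 9 into 4-[2,6-bis(benzyloxy)-3-methoxyphenyl]-2-methylbut-3-yn-2-ol F1.
- NBS in MeCN at −20 °C brominates the position ortho/para to the two benzyloxy groups, giving 4-[2,6-bis(benzyloxy)-3-bromo-5-methoxyphenyl]-2-methylbut-3-yn-2-ol F2. NBS is chosen over iodine electrophiles, which would trigger alkyne iodocyclisation.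
- B2pin2, PdCl2(dppf) and KOAc give 4-[2,6-bis(benzyloxy)-3-methoxy-5-(4,4,5,5-tetramethyl-1,3,2-dioxaborolan-2-yl)phenyl]-2-methylbut-3-yn-2-ol F3.
- In parallel, I2 in CHCl3 turns 3 into 5,7-bis(benzyloxy)-3-iodo-4H-chromen-4-one F4.
- Suzuki–Miyaura coupling of F3 and F4 (PdCl2(dppf), K2CO3, dioxane/water) gives 5,7-bis(benzyloxy)-3-[2,4-bis(benzyloxy)-3-(3-hydroxy-3-methylbut-1-yn-1-yl)-5-methoxyphenyl]-4H-chromen-4-one F5.
- Hydrogenation over Pd/C as in step 8 then delivers 13.

**Step 5** has two risks. The peracid may attack the electron-rich aryl alkyne, and the freed o-alkynylphenol 9 may close 5-endo-dig to a benzofuran, helped by traces of Pd or Cu carried over from step 4. The fallback changes the order of events so that no free o-alkynylphenol ever exists. It sets out from 5 and comes back at 10.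
- mCPBA gives 3-(benzyloxy)-2-bromo-4-methoxyphenyl formate F6.
- Catalytic K2CO3 in MeOH gives 3-(benzyloxy)-2-bromo-4-methoxyphenol F7.
- PhI(OAc)2 in MeOH gives 3-(benzyloxy)-2-bromo-4,4-dimethoxycyclohexa-2,5-dien-1-one F8.
- This alpha-bromo enone is coupled with 6 under Sonogashira conditions (PdCl2(PPh3)2, CuI, Et3N, THF, rt) to give 10 directly.

**Step 8** has three risks: over-reduction of the chromone C2=C3 bond to the isoflavanone, loss of the propargylic OH, and Pd-induced closure of the alkynylphenol. The fallback separates the two tasks. It sets out from 12 and comes back at 13.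
- Metal-free diimide, generated from 2-nitrobenzenesulfonylhydrazide and Et3N at rt, saturates only the non-polar alkyne. This gives 5,7-bis(benzyloxy)-3-[4-(benzyloxy)-2-hydroxy-3-(3-hydroxy-3-methylbutyl)-5-methoxyphenyl]-4H-chromen-4-one F9.
- Transfer hydrogenolysis with 1,4-cyclohexadiene and 10% Pd/C in EtOH then removes the benzyl groups without a hydrogen atmosphere, giving 13.

**Further compounds**
F1 | step 7 | 4-[2,6-bis(benzyloxy)-3-methoxyphenyl]-2-methylbut-3-yn-2-ol | COc1ccc(OCc2ccccc2)c(C#CC(C)(C)O)c1OCc1ccccc1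
F2 | step 7 | 4-[2,6-bis(benzyloxy)-3-bromo-5-methoxyphenyl]-2-methylbut-3-yn-2-ol | COc1cc(Br)c(OCc2ccccc2)c(C#CC(C)(C)O)c1OCc1ccccc1
F3 | step 7 | 4-[2,6-bis(benzyloxy)-3-methoxy-5-(4,4,5,5-tetramethyl-1,3,2-dioxaborolan-2-yl)phenyl]-2-methylbut-3-yn-2-ol | COc1cc(B2OC(C)(C)C(C)(C)O2)c(OCc2ccccc2)c(C#CC(C)(C)O)c1OCc1ccccc1
F4 | step 7 | 5,7-bis(benzyloxy)-3-iodo-4H-chromen-4-one | O=c1c(I)coc2cc(OCc3ccccc3)cc(OCc3ccccc3)c12
F5 | step 7 | 5,7-bis(benzyloxy)-3-[2,4-bis(benzyloxy)-3-(3-hydroxy-3-methylbut-1-yn-1-yl)-5-methoxyphenyl]-4H-chromen-4-one | O=c1c(-c2cc(OC)c(OCc3ccccc3)c(C#CC(C)(C)O)c2OCc2ccccc2)coc2cc(OCc3ccccc3)cc(OCc3ccccc3)c12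
F6 | step 5 | 3-(benzyloxy)-2-bromo-4-methoxyphenyl formate | O=COc1ccc(OC)c(OCc2ccccc2)c1Br
F7 | step 5 | 3-(benzyloxy)-2-bromo-4-methoxyphenol | Oc1ccc(OC)c(OCc2ccccc2)c1Br
F8 | step 5 | 3-(benzyloxy)-2-bromo-4,4-dimethoxycyclohexa-2,5-dien-1-one | O=C1C=CC(OC)(OC)C(OCc2ccccc2)=C1Br
F9 | step 8 | 5,7-bis(benzyloxy)-3-[4-(benzyloxy)-2-hydroxy-3-(3-hydroxy-3-methylbutyl)-5-methoxyphenyl]-4H-chromen-4-one | O=c1c(-c2cc(OC)c(OCc3ccccc3)c(CCC(C)(C)O)c2O)coc2cc(OCc3ccccc3)cc(OCc3ccccc3)c12
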